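**Strategy.** The plan rests on cutting ring A at two adjacent bonds, C6–O (to the ring B oxygen) and C1–CO2H. Because C6 (aryloxy), C1 (carboxyl) and C2 (methoxy) sit side by side on ring A, a 3-methoxyaryne spanning C1–C6 can accept the hindered ring B phenoxide at C6 and carbon dioxide at C1 in a single operation, the C2 methoxy group fixing the orientation. The aryne precursor is a ring A 2-(trimethylsilyl)aryl triflate (silicon at C1, triflate at C6) carrying the (S) diol side chain as a cyclic di-tert-butylsilylene; ring B enters as a phenol with its C2′ oxygen benzylated and its C6′ hydroxymethyl silylated.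

Key step: step 12

Remarks on the chemistry:
- Numbering: ring A is C1 (CO2H), C2 (OMe), C3 (side chain), C6 (aryloxy); ring B is C1′ (ether carbon), C2′ (OH), C4′ (CH3), C6′ (CH2OH).
- The carbinol carbon of the target is (S) (O > aryl > CH2 > H); the structures needed no correction.
- Assumption: the methallylborane made from (−)-Ipc2BOMe (B-methoxydiisopinocampheylborane of the (+)-α-pinene series) adds to the Si face of aryl aldehydes, as it does with benzaldehyde.

**Ring A: aryne precursor**

Step 1
Reactants: 1 4-hydroxy-2-methoxybenzaldehyde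
Product: 2 4-formyl-3-methoxyphenyl N-(propan-2-yl)carbamate
Conditions: i-PrNCO, Et3N (cat.), CH2Cl2, rt
Reagents that add atoms: isopropyl isocyanate, CC(C)N=C=O
Why: Base-catalysed carbamoylation of the phenol masks the future C6 oxygen as a secondary carbamate, which later directs lithiation to C1 and can be removed under mild amine conditions.

Step 2
Reactants: 2 4-formyl-3-methoxyphenyl N-(propan-2-yl)carbamate
Product: 4 4-[(1S)-1-hydroxy-3-methylbut-3-en-1-yl]-3-methoxyphenyl N-(propan-2-yl)carbamate, via O-borinate adduct 3 (not isolated)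
Conditions: (−)-Ipc2BOMe, CH2=C(CH3)CH2MgCl, Et2O, 0 °C → rt; then 2, −78 °C; then 30% H2O2, pH 7 phosphate buffer, MeOH, 0 °C → rt
Reagents that add atoms: methallylmagnesium chloride (methallyl group, delivered through boron), CC(=C)C[Mg]Cl
Why: Brown asymmetric methallylboration passes through a closed chair transition state in which the isopinocampheyl groups expose the Si face of the aldehyde, which sets the (S) carbinol centre; the buffered peroxide work-up spares the base-labile carbamate.

Step 3
Reactants: 4 4-[(1S)-1-hydroxy-3-methylbut-3-en-1-yl]-3-methoxyphenyl N-(propan-2-yl)carbamate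
Product: 5 4-[(1S)-1,3-dihydroxy-3-methylbutyl]-3-methoxyphenyl N-(propan-2-yl)carbamate
Conditions: Co(acac)2 (cat.), PhSiH3, O2 (1 atm), THF, rt
Reagents that add atoms: dioxygen, O=O
Why: Mukaiyama hydration: hydrogen-atom transfer from a cobalt hydride to the 1,1-disubstituted alkene gives the tertiary radical, which is trapped by O2 and reduced to the Markovnikov tertiary alcohol without touching the benzylic centre.

Step 4
Reactants: 5 4-[(1S)-1,3-dihydroxy-3-methylbutyl]-3-methoxyphenyl N-(propan-2-yl)carbamate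
Product: 6 4-[(4S)-2,2-di-tert-butyl-6,6-dimethyl-1,3,2-dioxasilinan-4-yl]-3-methoxyphenyl N-(propan-2-yl)carbamate
Conditions: t-Bu2Si(OTf)2, 2,6-lutidine, CH2Cl2, 0 °C → rt
Reagents that add atoms: di-tert-butylsilyl bis(trifluoromethanesulfonate), CC(C)(C)[Si](OS(=O)(=O)C(F)(F)F)(OS(=O)(=O)C(F)(F)F)C(C)(C)C
Why: Silylene formation: the secondary hydroxyl is silylated first and the tertiary hydroxyl then closes the six-membered dioxasilinane intramolecularly (helped by the gem-dimethyl group), so one fluoride-labile group free of acidic hydrogens masks both hydroxyls.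

Step 5
Reactants: 6 4-[(4S)-2,2-di-tert-butyl-6,6-dimethyl-1,3,2-dioxasilinan-4-yl]-3-methoxyphenyl N-(propan-2-yl)carbamate
Product: 10 4-[(4S)-2,2-di-tert-butyl-6,6-dimethyl-1,3,2-dioxasilinan-4-yl]-3-methoxy-2-(trimethylsilyl)phenyl N-(propan-2-yl)carbamate, via N-silyl carbamate 7 (not isolated), via C1 aryllithium 8 (not isolated), via N-silyl C-silyl carbamate 9 (not isolated)
Conditions: TBSOTf, TMEDA, Et2O, 0 °C → rt; then n-BuLi, TMEDA, −78 °C; then TMSCl, −78 °C → rt; aq. NaHSO4
Reagents that add atoms: chlorotrimethylsilane, C[Si](C)(C)Cl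
Why: Directed ortho-metalation: after N-silylation in the flask, the carbamate and the C2 methoxy group together direct n-BuLi to the C1–H between them, and the aryllithium is silylated at −78 °C before an anionic ortho-Fries shift can set in; the N–Si bond is hydrolysed on work-up.

Step 6
Reactants: 10 4-[(4S)-2,2-di-tert-butyl-6,6-dimethyl-1,3,2-dioxasilinan-4-yl]-3-methoxy-2-(trimethylsilyl)phenyl N-(propan-2-yl)carbamate
Product: 12 4-[(4S)-2,2-di-tert-butyl-6,6-dimethyl-1,3,2-dioxasilinan-4-yl]-3-methoxy-2-(trimethylsilyl)phenyl trifluoromethanesulfonate, via C6 phenol 11 (not isolated)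
Conditions: DBU, Et2NH, MeCN, 40 °C; then PhNTf2, rt
Reagents that add atoms: N-phenylbis(trifluoromethanesulfonimide), O=S(=O)(N(c1ccccc1)S(=O)(=O)C(F)(F)F)C(F)(F)F
Why: The secondary carbamate fragments by an E1cB pathway to the phenoxide and isopropyl isocyanate (scavenged by Et2NH as a urea), and the phenoxide is triflated in the same flask by PhNTf2 under conditions too mild to break the C1–Si bond.

**Ring B: phenol**

Step 7
Reactants: 13 2-methoxy-4-methylphenol
Product: 14 2-hydroxy-3-methoxy-5-methylbenzaldehyde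
Conditions: MgCl2, Et3N, (CH2O)n, MeCN, reflux; aq. HCl
Reagents that add atoms: paraformaldehyde (as formaldehyde), C=O
Why: Magnesium-mediated ortho-formylation (Casnati–Skattebøl reaction): the magnesium phenoxide delivers formaldehyde to the only free position ortho to oxygen (the para position carries the methyl group), and a second formaldehyde oxidises the benzylic alkoxide to the aldehyde.

Step 8
Reactants: 14 2-hydroxy-3-methoxy-5-methylbenzaldehyde
Product: 15 2,3-dihydroxy-5-methylbenzaldehyde
Conditions: BBr3, CH2Cl2, −78 °C → rt; H2O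
Reagents that add atoms: none
Why: Lewis-acid ether cleavage: BBr3 demethylates the aryl methyl ether by bromide attack on the boron-activated O–CH3 group, a reaction well established for ortho-vanillin-type aldehydes.

Step 9
Reactants: 15 2,3-dihydroxy-5-methylbenzaldehyde
Product: 17 3-(benzyloxy)-2-hydroxy-5-methylbenzaldehyde, via disodium catecholate 16 (not isolated)
Conditions: NaH (2.2 equiv), DMSO, rt; then BnBr (1.0 equiv), rt; aq. HCl
Reagents that add atoms: benzyl bromide, BrCc1ccccc1
Why: Williamson etherification of the dianion: the phenoxide ortho to the formyl group is delocalised into and chelated by the carbonyl, so the more basic phenoxide meta to it (the future C2′ oxygen) takes the single equivalent of benzyl bromide.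

Step 10
Reactants: 17 3-(benzyloxy)-2-hydroxy-5-methylbenzaldehyde
Product: 18 2-(benzyloxy)-6-(hydroxymethyl)-4-methylphenol
Conditions: NaBH4, MeOH/THF, 0 °C
Reagents that add atoms: none
Why: Borohydride reduction of the aryl aldehyde gives the benzylic alcohol, and a neutral work-up avoids ortho-quinone methide formation from the salicyl alcohol.

Step 11
Reactants: 18 2-(benzyloxy)-6-(hydroxymethyl)-4-methylphenol
Product: 19 2-(benzyloxy)-6-({[tert-butyl(dimethyl)silyl]oxy}methyl)-4-methylphenol
Conditions: TBSCl (1.05 equiv), imidazole, CH2Cl2, 0 °C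
Reagents that add atoms: tert-butyldimethylsilyl chloride, CC(C)(C)[Si](C)(C)Cl
Why: Chemoselective silylation: the primary benzylic hydroxyl reacts faster than the hydrogen-bonded phenol flanked by two ortho substituents, which leaves the nucleophilic oxygen of ring B free.

**Coupling and unmasking**

Step 12
Reactants: 12 4-[(4S)-2,2-di-tert-butyl-6,6-dimethyl-1,3,2-dioxasilinan-4-yl]-3-methoxy-2-(trimethylsilyl)phenyl trifluoromethanesulfonate; 19 2-(benzyloxy)-6-({[tert-butyl(dimethyl)silyl]oxy}methyl)-4-methylphenol; 20 carbon dioxide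
Product: 24 6-[2-(benzyloxy)-6-({[tert-butyl(dimethyl)silyl]oxy}methyl)-4-methylphenoxy]-3-[(4S)-2,2-di-tert-butyl-6,6-dimethyl-1,3,2-dioxasilinan-4-yl]-2-methoxybenzoic acid, via potassium phenoxide 21 (not isolated), via C1–C6 aryne 22 (not isolated), via C1 arylpotassium 23 (not isolated)
Conditions: 19 (1.5 equiv), KH, THF, 0 °C; 18-crown-6; then CO2 (1 atm), KF (2 equiv), 12 (slow addition), 0 °C → rt; cold dilute HCl
Reagents that add atoms: carbon dioxide (compound 20), O=C=O
Why: Proposed new method: fluoride attacks the C1 trimethylsilyl group of 12 and triflate departs from C6 to give aryne 22, the oxygen of the conjugate-acid-free potassium phenoxide 21 adds to C6, and the C1 aryl anion 23 is intercepted by CO2 to form the C1–CO2K bond, released as acid 24 on acidification. The closest known reaction types are the KF/18-crown-6-promoted three-component couplings of arynes with amines or phosphines and CO2 and the aryne–salicylate annulation, where the aryl anion left by phenoxide addition is caught by an ester carbonyl; intermolecular CO2 capture after addition of an anionic oxygen nucleophile has not been demonstrated. No ring is closed and no stereocentre is formed, the (4S) centre being held in the silylene away from the reacting carbons. Regioselectivity rests on the C2 methoxy group, whose inductive pull stabilises charge at C1 and leaves C6 the more electrophilic and less hindered terminus for the bulky 2,6-disubstituted phenoxide. Carboxylation should outrun protonation because the phenoxide is made with KH (H2 is the only by-product), THF replaces C–H-acidic acetonitrile and neither partner carries OH or NH, while CO2 at 1 atm keeps the reversibly carbonated, hindered phenoxide available for the aryne. Fluoride is used close to stoichiometry so that the TBS ether and the silylene, far slower to react than the aryl–SiMe3 bond activated by the ortho triflate, are left intact.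

Step 13
Reactants: 24 6-[2-(benzyloxy)-6-({[tert-butyl(dimethyl)silyl]oxy}methyl)-4-methylphenoxy]-3-[(4S)-2,2-di-tert-butyl-6,6-dimethyl-1,3,2-dioxasilinan-4-yl]-2-methoxybenzoic acid
Product: 25 6-[2-({[tert-butyl(dimethyl)silyl]oxy}methyl)-6-hydroxy-4-methylphenoxy]-3-[(4S)-2,2-di-tert-butyl-6,6-dimethyl-1,3,2-dioxasilinan-4-yl]-2-methoxybenzoic acid
Conditions: H2 (1 atm), 10% Pd/C, EtOAc, rt
Reagents that add atoms: none
Why: Catalytic hydrogenolysis of the aryl benzyl ether: in ethyl acetate the hindered benzylic silyl ethers (ring B CH2OTBS and the ring A silylene) resist C–O hydrogenolysis and the diaryl ether is inert, so only the C2′ oxygen is unmasked.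

Step 14
Reactants: 25 6-[2-({[tert-butyl(dimethyl)silyl]oxy}methyl)-6-hydroxy-4-methylphenoxy]-3-[(4S)-2,2-di-tert-butyl-6,6-dimethyl-1,3,2-dioxasilinan-4-yl]-2-methoxybenzoic acid
Product: 26 3-[(1S)-1,3-dihydroxy-3-methylbutyl]-6-[2-hydroxy-6-(hydroxymethyl)-4-methylphenoxy]-2-methoxybenzoic acid (target)
Conditions: HF·pyridine, pyridine, THF, 0 °C → rt
Reagents that add atoms: none
Why: Fluoride-mediated desilylation: buffered HF·pyridine cleaves the primary TBS ether and both Si–O bonds of the silylene, and the near-neutral medium should avoid ionisation of the electron-rich benzylic carbinol, so the (S) centre is retained.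

**Compound list**

1 | 4-hydroxy-2-methoxybenzaldehyde | COc1cc(O)ccc1C=O | starting material
2 | 4-formyl-3-methoxyphenyl N-(propan-2-yl)carbamate | COc1cc(OC(=O)NC(C)C)ccc1C=O | intermediate
3 | O-diisopinocampheylborinate of 4 (formed in the flask) | COc1cc(OC(=O)NC(C)C)ccc1[C@@H](OB([C@@H]2C[C@@H]3C[C@H]([C@H]2C)C3(C)C)[C@@H]4C[C@@H]5C[C@H]([C@H]4C)C5(C)C)CC(C)=C | intermediate
4 | 4-[(1S)-1-hydroxy-3-methylbut-3-en-1-yl]-3-methoxyphenyl N-(propan-2-yl)carbamate | COc1cc(OC(=O)NC(C)C)ccc1[C@@H](O)CC(C)=C | intermediate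
5 | 4-[(1S)-1,3-dihydroxy-3-methylbutyl]-3-methoxyphenyl N-(propan-2-yl)carbamate | COc1cc(OC(=O)NC(C)C)ccc1[C@@H](O)CC(C)(C)O | intermediate
6 | 4-[(4S)-2,2-di-tert-butyl-6,6-dimethyl-1,3,2-dioxasilinan-4-yl]-3-methoxyphenyl N-(propan-2-yl)carbamate | COc1cc(OC(=O)NC(C)C)ccc1[C@@H]2CC(C)(C)O[Si](C(C)(C)C)(C(C)(C)C)O2 | intermediate
7 | N-(tert-butyldimethylsilyl) derivative of 6 (formed in the flask) | COc1cc(OC(=O)N(C(C)C)[Si](C)(C)C(C)(C)C)ccc1[C@@H]2CC(C)(C)O[Si](C(C)(C)C)(C(C)(C)C)O2 | intermediate
8 | C1 aryllithium of 7 (lithium between OMe and the carbamate oxygen; formed in the flask) | COc1c([Li])c(OC(=O)N(C(C)C)[Si](C)(C)C(C)(C)C)ccc1[C@@H]2CC(C)(C)O[Si](C(C)(C)C)(C(C)(C)C)O2 | intermediate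
9 | N-(tert-butyldimethylsilyl) derivative of 10 (formed in the flask) | COc1c([Si](C)(C)C)c(OC(=O)N(C(C)C)[Si](C)(C)C(C)(C)C)ccc1[C@@H]2CC(C)(C)O[Si](C(C)(C)C)(C(C)(C)C)O2 | intermediate
10 | 4-[(4S)-2,2-di-tert-butyl-6,6-dimethyl-1,3,2-dioxasilinan-4-yl]-3-methoxy-2-(trimethylsilyl)phenyl N-(propan-2-yl)carbamate | COc1c([Si](C)(C)C)c(OC(=O)NC(C)C)ccc1[C@@H]2CC(C)(C)O[Si](C(C)(C)C)(C(C)(C)C)O2 | intermediate
11 | 4-[(4S)-2,2-di-tert-butyl-6,6-dimethyl-1,3,2-dioxasilinan-4-yl]-3-methoxy-2-(trimethylsilyl)phenol (formed in the flask as its DBU salt) | COc1c([Si](C)(C)C)c(O)ccc1[C@@H]2CC(C)(C)O[Si](C(C)(C)C)(C(C)(C)C)O2 | intermediate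
12 | 4-[(4S)-2,2-di-tert-butyl-6,6-dimethyl-1,3,2-dioxasilinan-4-yl]-3-methoxy-2-(trimethylsilyl)phenyl trifluoromethanesulfonate (ring A aryne precursor: SiMe3 at C1, OTf at C6) | COc1c([Si](C)(C)C)c(OS(=O)(=O)C(F)(F)F)ccc1[C@@H]2CC(C)(C)O[Si](C(C)(C)C)(C(C)(C)C)O2 | intermediate
13 | 2-methoxy-4-methylphenol | COc1cc(C)ccc1O | starting material
14 | 2-hydroxy-3-methoxy-5-methylbenzaldehyde | COc1cc(C)cc(C=O)c1O | intermediate
15 | 2,3-dihydroxy-5-methylbenzaldehyde | Cc1cc(O)c(O)c(C=O)c1 | intermediate
16 | disodium 3-formyl-5-methylbenzene-1,2-diolate (formed in the flask) | Cc1cc([O-])c([O-])c(C=O)c1.[Na+].[Na+] | intermediate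
17 | 3-(benzyloxy)-2-hydroxy-5-methylbenzaldehyde | Cc1cc(OCc2ccccc2)c(O)c(C=O)c1 | intermediate
18 | 2-(benzyloxy)-6-(hydroxymethyl)-4-methylphenol | Cc1cc(OCc2ccccc2)c(O)c(CO)c1 | intermediate
19 | 2-(benzyloxy)-6-({[tert-butyl(dimethyl)silyl]oxy}methyl)-4-methylphenol (ring B phenol) | Cc1cc(OCc2ccccc2)c(O)c(CO[Si](C)(C)C(C)(C)C)c1 | intermediate
20 | carbon dioxide | O=C=O | starting material
21 | potassium 2-(benzyloxy)-6-({[tert-butyl(dimethyl)silyl]oxy}methyl)-4-methylphenoxide (formed in the flask) | Cc1cc(OCc2ccccc2)c([O-])c(CO[Si](C)(C)C(C)(C)C)c1.[K+] | intermediate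
22 | (4S)-2,2-di-tert-butyl-4-(2-methoxy-3,4-didehydrophenyl)-6,6-dimethyl-1,3,2-dioxasilinane (ring A C1–C6 aryne; formed in the flask) | COC1=C([C@@H]2CC(C)(C)O[Si](C(C)(C)C)(C(C)(C)C)O2)C=CC#C1 | intermediate
23 | C1 arylpotassium adduct of 21 and 22 (potassium at C1, aryloxy at C6; formed in the flask) | COc1[c-]c(Oc2c(OCc3ccccc3)cc(C)cc2CO[Si](C)(C)C(C)(C)C)ccc1[C@@H]4CC(C)(C)O[Si](C(C)(C)C)(C(C)(C)C)O4.[K+] | intermediate
24 | 6-[2-(benzyloxy)-6-({[tert-butyl(dimethyl)silyl]oxy}methyl)-4-methylphenoxy]-3-[(4S)-2,2-di-tert-butyl-6,6-dimethyl-1,3,2-dioxasilinan-4-yl]-2-methoxybenzoic acid | COc1c(C(=O)O)c(Oc2c(OCc3ccccc3)cc(C)cc2CO[Si](C)(C)C(C)(C)C)ccc1[C@@H]4CC(C)(C)O[Si](C(C)(C)C)(C(C)(C)C)O4 | intermediate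
25 | 6-[2-({[tert-butyl(dimethyl)silyl]oxy}methyl)-6-hydroxy-4-methylphenoxy]-3-[(4S)-2,2-di-tert-butyl-6,6-dimethyl-1,3,2-dioxasilinan-4-yl]-2-methoxybenzoic acid | COc1c(C(=O)O)c(Oc2c(O)cc(C)cc2CO[Si](C)(C)C(C)(C)C)ccc1[C@@H]3CC(C)(C)O[Si](C(C)(C)C)(C(C)(C)C)O3 | intermediate
26 | 3-[(1S)-1,3-dihydroxy-3-methylbutyl]-6-[2-hydroxy-6-(hydroxymethyl)-4-methylphenoxy]-2-methoxybenzoic acid | COc1c([C@@H](O)CC(C)(C)O)ccc(Oc2c(O)cc(C)cc2CO)c1C(=O)O | target

**Step count**

Total: 14 steps (steps 1–6 for ring A, 7–11 for ring B, 12 for the coupling, 13–14 for unmasking).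
Longest linear sequence: 9 steps (steps 1–6, then 12–14, from 1 to 26).

**Steps most likely to fail**

1. Step 12 (carries the label). The C1 aryl anion may be protonated faster than it is carboxylated, either by adventitious water or by intramolecular proton transfer from the ring B benzylic positions. The phenoxide may also be tied up as its carbonate so that aryne capture slows, or fluoride may begin to strip silyl groups.
   Fallback (known chemistry): the two bonds are made one after the other. Setting out from 12 and 19, CsF in MeCN at rt without CO2 should give the plain aryne O-arylation product (4S)-4-{4-[2-(benzyloxy)-6-({[tert-butyl(dimethyl)silyl]oxy}methyl)-4-methylphenoxy]-2-methoxyphenyl}-2,2-di-tert-butyl-6,6-dimethyl-1,3,2-dioxasilinane F1, in which C1 carries hydrogen. Since that C1–H lies between the methoxy and aryloxy oxygens, directed ortho-lithiation (n-BuLi, TMEDA, THF, −78 → −20 °C) and a CO2 quench, followed by acidification, should give 24, where the route is rejoined.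

2. Step 5. n-BuLi may remove the benzylic carbinol hydrogen (with silyl migration from oxygen to carbon), open the silylene or metalate C5 in place of C1, and the lithiated carbamate may undergo an anionic ortho-Fries shift.
   Fallback: silicon is installed before the side chain exists. Setting out from 2, ethylene glycol with catalytic TsOH in refluxing toluene should give the acetal 4-(1,3-dioxolan-2-yl)-3-methoxyphenyl N-(propan-2-yl)carbamate F2. The silylation sequence of step 5 on this small substrate should give 4-(1,3-dioxolan-2-yl)-3-methoxy-2-(trimethylsilyl)phenyl N-(propan-2-yl)carbamate F3, and PPTS in aqueous acetone should release 4-formyl-3-methoxy-2-(trimethylsilyl)phenyl N-(propan-2-yl)carbamate F4. Methallylboration as in step 2 should then give 4-[(1S)-1-hydroxy-3-methylbut-3-en-1-yl]-3-methoxy-2-(trimethylsilyl)phenyl N-(propan-2-yl)carbamate F5, and hydration as in step 3 should give 4-[(1S)-1,3-dihydroxy-3-methylbutyl]-3-methoxy-2-(trimethylsilyl)phenyl N-(propan-2-yl)carbamate F6. Silylene formation as in step 4 returns to the route at 10.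

3. Step 9. Benzylation may occur at the oxygen next to the formyl group, or at both oxygens, if the dianion is incompletely formed or equilibrates with the monoanion.
   Fallback: both oxygens are benzylated and one benzyl group is then removed selectively. Setting out from 15, BnBr (2.5 equiv) and K2CO3 in DMF should give 2,3-bis(benzyloxy)-5-methylbenzaldehyde F7. MgBr2·OEt2 in toluene/Et2O at reflux should then cleave only the benzyl ether ortho to the formyl group through a magnesium chelate, returning to the route at 17.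

**Further compounds**

F1 | step 12 | (4S)-4-{4-[2-(benzyloxy)-6-({[tert-butyl(dimethyl)silyl]oxy}methyl)-4-methylphenoxy]-2-methoxyphenyl}-2,2-di-tert-butyl-6,6-dimethyl-1,3,2-dioxasilinane | COc1cc(Oc2c(OCc3ccccc3)cc(C)cc2CO[Si](C)(C)C(C)(C)C)ccc1[C@@H]4CC(C)(C)O[Si](C(C)(C)C)(C(C)(C)C)O4
F2 | step 5 | 4-(1,3-dioxolan-2-yl)-3-methoxyphenyl N-(propan-2-yl)carbamate | COc1cc(OC(=O)NC(C)C)ccc1C2OCCO2
F3 | step 5 | 4-(1,3-dioxolan-2-yl)-3-methoxy-2-(trimethylsilyl)phenyl N-(propan-2-yl)carbamate | COc1c([Si](C)(C)C)c(OC(=O)NC(C)C)ccc1C2OCCO2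
F4 | step 5 | 4-formyl-3-methoxy-2-(trimethylsilyl)phenyl N-(propan-2-yl)carbamate | COc1c([Si](C)(C)C)c(OC(=O)NC(C)C)ccc1C=O
F5 | step 5 | 4-[(1S)-1-hydroxy-3-methylbut-3-en-1-yl]-3-methoxy-2-(trimethylsilyl)phenyl N-(propan-2-yl)carbamate | COc1c([Si](C)(C)C)c(OC(=O)NC(C)C)ccc1[C@@H](O)CC(C)=C
F6 | step 5 | 4-[(1S)-1,3-dihydroxy-3-methylbutyl]-3-methoxy-2-(trimethylsilyl)phenyl N-(propan-2-yl)carbamate | COc1c([Si](C)(C)C)c(OC(=O)NC(C)C)ccc1[C@@H](O)CC(C)(C)O
F7 | step 9 | 2,3-bis(benzyloxy)-5-methylbenzaldehyde | Cc1cc(OCc2ccccc2)c(OCc2ccccc2)c(C=O)c1
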